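A direct plan would tribrominate 4-methylbenzene-1,2-diol A1 to 3,4,6-tribromo-5-methylbenzene-1,2-diol A2, oxidise A2 to the o-quinone A3, let A3 tautomerise to the p-quinone methide A4, and trap A4 twice with urea A5 to form both benzylic C–N bonds.
- The oxidation of A2 to A3, with a reductive return at the end, would be a redox detour that builds no bond. It passes through an isolated, sensitive tribromo-o-quinone that can oxidise every catechol in the flask.
- The double N-benzylation of A5 through A4 would carry the only skeletal bonds of the plan on one untested tautomerisation and 1,6-addition relay. Urea is a weak, ambident nucleophile, and two such events must succeed on one urea.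
- The benzylic carbon would enter as the methyl group of A1, at the wrong oxidation level. This is what forces the quinone chemistry, and it keeps the plan linear on the full aromatic core.

**Retrosynthetic overview of the new route**

- Both aryl–CH2 bonds are cut. The N–CH2 carbons and the urea come together as 1,3-bis(hydroxymethyl)urea, and each ring comes from 4-bromocatechol.
- The feature used: in each benzene ring of the target, C1 (bearing CH2N) is para to the C4 hydroxyl and the C2 bromine is para to the C5 hydroxyl. These are the two carbons at which a catechol takes electrophiles first.
- The remaining bromines at C3 and C6, each ortho to a hydroxyl, are added last in one fourfold bromination. No ring is formed in the route.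
- The benzylic carbon stays at the formaldehyde level throughout, urea never acts as a nucleophile, and there is no quinone and no protecting group.

Key step: step 1

Remark on the chemistry: the target is achiral and has no stereocentre, so no step has to set configuration. 4-Bromocatechol and 1,3-bis(hydroxymethyl)urea are taken as commercial.

**Route**

Step 1
Reactants: 1 4-bromobenzene-1,2-diol (4-bromocatechol, 4 equiv); 2 1,3-bis(hydroxymethyl)urea (1 equiv)
Product: 4 1,3-bis[(2-bromo-4,5-dihydroxyphenyl)methyl]urea, via mono-adduct 3 (not isolated)
Conditions: CF3CO2H/AcOH 1:3, 0 °C → rt, 16 h, Ar; 2 added in portions to 1; evaporate, triturate with Et2O (recovers excess 1), recrystallise from aq EtOH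
Reagents that add atoms: none
Why: Acid ionises each N–CH2OH arm of 2 to an N-carbamoyl iminium ion, which is attacked by C5 of 1 (catechol numbering, para to the C2 hydroxyl) in an electrophilic aromatic substitution; the first event gives mono-adduct 3, and the second arm then reacts in the same way with another molecule of 1, so both aryl–CH2 bonds and the whole C15N2 skeleton are made in one flask. The closest known reaction type is the Tscherniac–Einhorn amidoalkylation in its ureidoalkylation form, the acid condensation of methylolureas with phenols to N,N'-bis(hydroxybenzyl)ureas. No ring is closed and no stereocentre is formed. The step needs para over ortho attack, one substitution per ring, and arene capture over self-condensation of 2: C5 is the carbon at which 4-bromocatechol takes its second electrophile (bromination gives 4,5-dibromocatechol), the C4 bromine blocks the other para carbon so that the product ring keeps only the slower ortho carbons, O-attack by a phenol oxygen is reversible in acid whereas C-attack is not, and the excess of 1 with portionwise addition of 2 keeps the iminium ion surrounded by arene. The diluted acid and the low temperature should keep the new p-hydroxybenzyl–N bonds from ionising again.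

Step 2
Reactants: 4 1,3-bis[(2-bromo-4,5-dihydroxyphenyl)methyl]urea
Product: 5 1,3-bis[(2,3,6-tribromo-4,5-dihydroxyphenyl)methyl]urea
Conditions: Br2 (4.2 equiv, dropwise in AcOH), NaOAc (4.4 equiv), AcOH, 10 °C → rt, dark, 2 h; aq NaHSO3 work-up, filter
Reagents that add atoms: bromine, BrBr
Why: Electrophilic aromatic bromination, in which C3 and C6 of each ring are the only free ring carbons and each is ortho to a hydroxyl, so that four equivalents of bromine should stop at the hexabromide as in the conversion of 4,5-dibromocatechol into tetrabromocatechol, while NaOAc takes up the HBr to spare the p-hydroxybenzyl–N bonds and the bisulfite work-up returns any o-quinone or N-bromo urea to the product.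

**Compound list**

1 | 4-bromobenzene-1,2-diol (4-bromocatechol) | Oc1ccc(Br)cc1O | starting material
2 | 1,3-bis(hydroxymethyl)urea (N,N'-dimethylolurea) | O=C(NCO)NCO | starting material
3 | 1-[(2-bromo-4,5-dihydroxyphenyl)methyl]-3-(hydroxymethyl)urea | O=C(NCO)NCc1cc(O)c(O)cc1Br | intermediate (not isolated)
4 | 1,3-bis[(2-bromo-4,5-dihydroxyphenyl)methyl]urea | O=C(NCc1cc(O)c(O)cc1Br)NCc1cc(O)c(O)cc1Br | intermediate
5 | 1,3-bis[(2,3,6-tribromo-4,5-dihydroxyphenyl)methyl]urea | O=C(NCc1c(Br)c(O)c(O)c(Br)c1Br)NCc1c(Br)c(O)c(O)c(Br)c1Br | target

**Step count and risks**

Total step count: 2. Longest linear sequence: 2.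

Steps most likely to fail (the route has only two steps, so both are given and there is no third):

1. Step 1. The process at risk is the capture of the ureidomethyl cation by the arene. Three things can outrun the clean double substitution: self-condensation of 2 to methylene-bridged polyureas, attack at an ortho carbon or a second substitution on one ring, and acid transfer of a benzyl group from nitrogen to excess arene. The fallback gives up the two-directional electrophile and sets out from compound 1. A Tscherniac–Einhorn reaction with the monofunctional N-(hydroxymethyl)phthalimide (MeSO3H/AcOH, rt), which cannot self-condense, should give 2-[(2-bromo-4,5-dihydroxyphenyl)methyl]isoindoline-1,3-dione F1, to be purified by crystallisation. Hydrazinolysis (N2H4·H2O, EtOH, reflux, Ar) would free 4-(aminomethyl)-5-bromobenzene-1,2-diol F2. Two molecules of F2 would then be joined with diphenyl carbonate (0.5 equiv, Et3N, DMSO, 60 °C) to come back to the route at compound 4. Any aryl carbonate or carbamate formed at a catechol oxygen is itself an acyl donor towards the amine, so the urea is the sink.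

2. Step 2. The process at risk is attack of bromine at the ring carbon that carries the CH2N arm, with loss of the side chain as a ureidomethyl cation. A second risk is over-oxidation to an o-quinone whose tautomerisation to a quinone methide expels the urea nitrogen. The fallback moves the bromination ahead of the urea. It sets out from compound 1 and passes through the phthalimide F1 described above, whose imide nitrogen cannot stabilise a departing CH2 cation. Bromination of F1 (Br2, 2.1 equiv, AcOH, rt) should give 2-[(2,3,6-tribromo-4,5-dihydroxyphenyl)methyl]isoindoline-1,3-dione F3. Hydrazinolysis would free 4-(aminomethyl)-3,5,6-tribromobenzene-1,2-diol F4, and two molecules of F4 would be joined with diphenyl carbonate as above, coming back to the route at the target 5.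

Further compounds
F1 | step 1 | 2-[(2-bromo-4,5-dihydroxyphenyl)methyl]isoindoline-1,3-dione | O=C1c2ccccc2C(=O)N1Cc1cc(O)c(O)cc1Br
F2 | step 1 | 4-(aminomethyl)-5-bromobenzene-1,2-diol | NCc1cc(O)c(O)cc1Br
F3 | step 2 | 2-[(2,3,6-tribromo-4,5-dihydroxyphenyl)methyl]isoindoline-1,3-dione | O=C1c2ccccc2C(=O)N1Cc1c(Br)c(O)c(O)c(Br)c1Br
F4 | step 2 | 4-(aminomethyl)-3,5,6-tribromobenzene-1,2-diol | NCc1c(Br)c(O)c(O)c(Br)c1Br
A1 | direct plan | 4-methylbenzene-1,2-diol (4-methylcatechol) | Cc1ccc(O)c(O)c1
A2 | direct plan | 3,4,6-tribromo-5-methylbenzene-1,2-diol | Cc1c(Br)c(O)c(O)c(Br)c1Br
A3 | direct plan | 3,4,6-tribromo-5-methylcyclohexa-3,5-diene-1,2-dione | CC1=C(Br)C(=O)C(=O)C(Br)=C1Br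
A4 | direct plan | 2,3,5-tribromo-6-hydroxy-4-methylidenecyclohexa-2,5-dien-1-one | C=C1C(Br)=C(O)C(=O)C(Br)=C1Br
A5 | direct plan | urea | NC(N)=O
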